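**Strategy.** The seven-membered ring is disconnected at C8–C8a (azulene numbering: C1 acetate, C3 carbinol, C4 aroyloxy, C7 ketone, C8a angular methyl). The oxygenated carbons C3 (five-membered ring) and C7 (seven-membered ring) are 1,5-related through C3a–C8a–C8, the signature of a de Mayo sequence. An intramolecular enone–enol acetate [2+2] photocycloaddition of a 2-substituted 3-methylcyclopentenone (C3 carbonyl; C4–C5–C6 tether with a silyloxy group at C4) forms C8–C8a and a sacrificial C3a–C7 bond in a cyclobutane with three contiguous fully substituted carbons; retro-aldol cleavage of C3a–C7 then releases the strain and unveils the trans-fused hydroazulene.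

Key step: step 8

Assumption: the methyl-bearing carbon of the side chain (future C6) is a sacrificial stereocentre that becomes sp2 in step 14; its S configuration is chosen only to place the methyl group on the convex face of the photoadduct.

Step 1
Reactants: 1 2-methylcyclopent-2-en-1-one
Product: 2 6-methyl-1,4-dioxaspiro[4.4]non-6-ene
Conditions: ethylene glycol, p-TsOH (cat.), benzene, reflux, azeotropic removal of water
Reagents that add atoms: ethylene glycol, OCCO
Why: Acid-catalysed ketalisation masks the carbonyl that becomes C1, and the trisubstituted alkene, being the more substituted isomer, should stay in place.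

Step 2
Reactants: 2 6-methyl-1,4-dioxaspiro[4.4]non-6-ene
Product: 3 6-methyl-1,4-dioxaspiro[4.4]non-6-en-8-one
Conditions: t-BuOOH, Rh2(cap)4 (dirhodium tetracaprolactamate, 1 mol %), K2CO3, CH2Cl2, rt
Reagents that add atoms: tert-butyl hydroperoxide, CC(C)(C)OO
Why: Radical allylic C–H oxidation at the only allylic ring methylene should give the enone whose carbonyl is the future C3, because the ketal carbon carries no hydrogen and the methyl group is less reactive.

Step 3
Reactants: 3 6-methyl-1,4-dioxaspiro[4.4]non-6-en-8-one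
Product: 4 7-iodo-6-methyl-1,4-dioxaspiro[4.4]non-6-en-8-one
Conditions: I2, K2CO3, DMAP (cat.), THF–H2O, rt
Reagents that add atoms: iodine, [I][I]
Why: Addition–elimination α-iodination of the enone (DMAP adds to the β-carbon, the enolate is iodinated, DMAP is expelled) should place the halogen on the future C3a.

Step 4
Reactants: 5 (E)-but-2-enal, 6 ethynyltri(propan-2-yl)silane
Product: 7 (S)-3-methyl-5-[tri(propan-2-yl)silyl]pent-4-ynal
Conditions: [Rh(OAc)(C2H4)2]2 (2.5 mol %), DTBM-segphos (antipode that gives the S product, 6 mol %), MeOH, 40 °C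
Reagents that add atoms: none
Why: Rhodium-catalysed asymmetric conjugate alkynylation (1,4-addition of an alkynylrhodium species) should set the methyl-bearing centre under ligand control, the bulky silyl group suppressing alkyne dimerisation.

Step 5
Reactants: 7 (S)-3-methyl-5-[tri(propan-2-yl)silyl]pent-4-ynal
Product: 8 (S)-3-methylpent-4-ynal
Conditions: AgF, MeOH, rt, dark; then 1 M HCl
Reagents that add atoms: none
Why: Fluoride-induced protodesilylation through the silver acetylide is non-basic, so the enolisable aldehyde and the stereocentre should survive.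

Step 6
Reactants: 8 (S)-3-methylpent-4-ynal
Product: 9 (S)-3-methyl-5-oxopent-1-en-2-yl acetate
Conditions: AcOH, [RuCl2(p-cymene)]2 (1 mol %), P(2-furyl)3, Na2CO3 (cat.), toluene, 50 °C
Reagents that add atoms: acetic acid, CC(=O)O
Why: Ruthenium-catalysed Markovnikov hydro-acyloxylation of the terminal alkyne should give the 1,1-disubstituted enol acetate under nearly neutral conditions that the aldehyde tolerates.

Step 7
Reactants: 4 7-iodo-6-methyl-1,4-dioxaspiro[4.4]non-6-en-8-one, 9 (S)-3-methyl-5-oxopent-1-en-2-yl acetate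
Product: 10 (3S,5R)-3-methyl-5-(6-methyl-8-oxo-1,4-dioxaspiro[4.4]non-6-en-7-yl)-5-[(triethylsilyl)oxy]pent-1-en-2-yl acetate
Conditions: CrCl2 (10 mol %), chiral oxazoline–sulfonamide ligand (antipode that gives the 5R carbinol, 12 mol %), NiCl2·(2,9-dimethyl-1,10-phenanthroline) (2 mol %), Mn, Et3SiCl, LiCl, MeCN, rt
Reagents that add atoms: chlorotriethylsilane, CC[Si](CC)(CC)Cl
Why: Nozaki–Hiyama–Kishi coupling, in which zerovalent nickel inserts into the carbon–iodine bond, the alkenyl group passes to trivalent chromium and adds to the aldehyde face selected by the chromium-bound ligand (5R, the future C4), while Et3SiCl frees the chromium (Mn returns it to the divalent state) and delivers the silyl ether, which also keeps the alkoxide from attacking the enol acetate.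

Step 8
Reactants: 10 (3S,5R)-3-methyl-5-(6-methyl-8-oxo-1,4-dioxaspiro[4.4]non-6-en-7-yl)-5-[(triethylsilyl)oxy]pent-1-en-2-yl acetate
Product: 11 4,7-dimethyl-10-oxo-2-[(triethylsilyl)oxy]spiro[tricyclo[5.3.0.0(1,5)]decane-8,2'-[1,3]dioxolan]-5-yl acetate (cyclobutane cis-fused to both five-membered rings, which lie anti to each other; silyloxy and C4-methyl groups on the convex face)
Conditions: hν (350 nm), degassed CH2Cl2 (5 mM), rt
Reagents that add atoms: none
Why: Excitation of the enone and intersystem crossing give the triplet, whose α-carbon (future C3a) attacks the internal carbon of the enol acetate (future C7) through a five-membered transition state, and the resulting triplet 1,4-biradical collapses after spin inversion by forming the C8–C8a bond, which closes the cyclobutane. The closest known reaction type is the intramolecular enone–alkene [2+2] photocycloaddition of the de Mayo type with an enol ester as the alkene partner. The cyclopentane C3a–C4–C5–C6–C7 is closed in the 5-exo-trig mode dictated by the three-atom tether (rule of five), and the four-membered ring by recombination of the 1,4-biradical, formally a 4-exo closure. The quaternary stereocentre C8a is set by the facial selectivity that the C4 silyloxy centre imposes through allylic 1,3-strain (the C4 hydrogen eclipses the C8a methyl group, so the tether reaches only one enone face), while the cis fusion at C3a and C7 is enforced by the strain of the two bicyclo[3.2.0] units and is erased again in step 9. The step needs straight instead of crossed regiochemistry, secured by the three-atom tether on the α-carbon; a single enone face, secured by the lone stereocentre next to the achiral ketal ring; and selective excitation, secured because only the enone absorbs above 320 nm.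

Step 9
Reactants: 11 photoadduct
Product: 15 transannular methyl ketal (trans-fused 7-methoxy-6,8a-dimethyl-4,7-epoxyperhydroazulen-3-one 1-ethylene ketal), via cyclobutanol 12 (not isolated), via silyl ether diketone 13 (not isolated), via hydroxy diketone 14 (not isolated)
Conditions: K2CO3, MeOH, 0 °C; then PPTS, MeOH, rt
Reagents that add atoms: methanol, CO
Why: Methanolysis of the tertiary acetate gives the cyclobutanolate, which undergoes strain-driven retro-aldol cleavage of the C3a–C7 bond (second half of the de Mayo reaction); the enolate should be protonated anti to the angular methyl group to give the trans ring fusion, and acidic methanol then removes the silyl group and closes the 4-hydroxy ketone to the bridged methyl ketal, in which the trans-fused epimer should also be the more stable one because both ring-fusion bonds of the cyclopentanone are equatorial on the oxane chair.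

Step 10
Reactants: 15 transannular methyl ketal
Product: 17 (3S,3aR,4R,6S,8aS)-3,4-dihydroxy-6,8a-dimethyl-3-(propan-2-yl)perhydroazulene-1,7-dione (trans-fused), via carbinol ketal 16 (not isolated)
Conditions: i-PrMgCl, CeCl3, THF, −78 °C; then 1 M HCl, THF, rt
Reagents that add atoms: isopropylmagnesium chloride, CC(C)[Mg]Cl; water, O
Why: Organocerium 1,2-addition to the only free carbonyl (C7 is locked in the bridged ketal) should occur on the face of H-3a, opposite the angular methyl group, which sets C3 with the hydroxyl cis to the C8a methyl group; aqueous acid then hydrolyses the bridged ketal and the dioxolane.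

Step 11
Reactants: 17 dihydroxy diketone, 18 4-[(tert-butyldimethylsilyl)oxy]benzoic acid
Product: 19 (3S,3aR,4R,6S,8aS)-3-hydroxy-6,8a-dimethyl-1,7-dioxo-3-(propan-2-yl)perhydroazulen-4-yl 4-[(tert-butyldimethylsilyl)oxy]benzoate
Conditions: DCC, DMAP (cat.), CH2Cl2, 0 °C to rt
Reagents that add atoms: none
Why: Steglich esterification should acylate the only secondary hydroxyl (C4), the hindered tertiary C3 hydroxyl being inert.

Step 12
Reactants: 19 keto ester
Product: 20 (1R,3S,3aR,4R,6S,8aS)-1,3-dihydroxy-6,8a-dimethyl-7-oxo-3-(propan-2-yl)perhydroazulen-4-yl 4-[(tert-butyldimethylsilyl)oxy]benzoate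
Conditions: Me4NBH(OAc)3, MeCN–AcOH (1:1), −20 °C
Reagents that add atoms: none
Why: Evans–Saksena reduction, in which the tertiary C3 hydroxyl binds the triacetoxyborohydride and delivers hydride to its own face of the C1 carbonyl, should give the 1,3-anti diol (C1 hydroxyl trans to the C3 hydroxyl and to the angular methyl group) and leave the isolated C7 ketone untouched.

Step 13
Reactants: 20 diol
Product: 21 (1R,3S,3aR,4R,6S,8aS)-1-acetoxy-3-hydroxy-6,8a-dimethyl-7-oxo-3-(propan-2-yl)perhydroazulen-4-yl 4-[(tert-butyldimethylsilyl)oxy]benzoate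
Conditions: Ac2O, DMAP (cat.), pyridine, CH2Cl2, 0 °C to rt
Reagents that add atoms: acetic anhydride, CC(=O)OC(C)=O
Why: DMAP-catalysed acetylation should take the secondary C1 hydroxyl and leave the tertiary C3 hydroxyl, flanked by the isopropyl group, free.

Step 14
Reactants: 21 saturated ketone
Product: 22 (1R,3S,3aR,4R,8aS)-1-acetoxy-3-hydroxy-6,8a-dimethyl-7-oxo-3-(propan-2-yl)-1,2,3,3a,4,7,8,8a-octahydroazulen-4-yl 4-[(tert-butyldimethylsilyl)oxy]benzoate
Conditions: IBX (2-iodoxybenzoic acid), DMSO–fluorobenzene, 70 °C
Reagents that add atoms: none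
Why: IBX dehydrogenation through the enol toward C6 (C8 has no β-hydrogen because C8a is quaternary) should give the endocyclic α-methyl enone and erase the sacrificial C6 stereocentre, no free secondary alcohol being left to oxidise.

Step 15
Reactants: 22 silyl-protected enone
Product: 23 (1R,3S,3aR,4R,8aS)-1-acetoxy-3-hydroxy-6,8a-dimethyl-7-oxo-3-(propan-2-yl)-1,2,3,3a,4,7,8,8a-octahydroazulen-4-yl 4-hydroxybenzoate
Conditions: HF·pyridine, THF, 0 °C
Reagents that add atoms: none
Why: Fluoride-mediated desilylation should cleave the phenolic silyl ether much faster than it touches the esters, and the acidic medium spares the base-sensitive γ-acyloxy enone.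

**Compound list**

1 | 2-methylcyclopent-2-en-1-one | CC1=CCCC1=O | starting material
2 | 6-methyl-1,4-dioxaspiro[4.4]non-6-ene | CC1=CCCC12OCCO2 | intermediate
3 | 6-methyl-1,4-dioxaspiro[4.4]non-6-en-8-one | CC1=CC(=O)CC12OCCO2 | intermediate
4 | 7-iodo-6-methyl-1,4-dioxaspiro[4.4]non-6-en-8-one | IC1=C(C)C2(OCCO2)CC1=O | intermediate
5 | (E)-but-2-enal | C/C=C/C=O | starting material
6 | ethynyltri(propan-2-yl)silane | C#C[Si](C(C)C)(C(C)C)C(C)C | starting material
7 | (S)-3-methyl-5-[tri(propan-2-yl)silyl]pent-4-ynal | O=CC[C@H](C)C#C[Si](C(C)C)(C(C)C)C(C)C | intermediate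
8 | (S)-3-methylpent-4-ynal | O=CC[C@H](C)C#C | intermediate
9 | (S)-3-methyl-5-oxopent-1-en-2-yl acetate | O=CC[C@H](C)C(OC(C)=O)=C | intermediate
10 | (3S,5R)-3-methyl-5-(6-methyl-8-oxo-1,4-dioxaspiro[4.4]non-6-en-7-yl)-5-[(triethylsilyl)oxy]pent-1-en-2-yl acetate | O=C1CC2(OCCO2)C(C)=C1[C@H](O[Si](CC)(CC)CC)C[C@H](C)C(OC(C)=O)=C | intermediate
11 | photoadduct: 4,7-dimethyl-10-oxo-2-[(triethylsilyl)oxy]spiro[tricyclo[5.3.0.0(1,5)]decane-8,2'-[1,3]dioxolan]-5-yl acetate, cis,anti,cis-fused, silyloxy and C4-methyl on the convex face | O=C1CC2(OCCO2)[C@@]3(C)C[C@]4(OC(C)=O)[C@@H](C)C[C@@H](O[Si](CC)(CC)CC)[C@]134 | intermediate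
12 | cyclobutanol (11 without the acetyl group) | O=C1CC2(OCCO2)[C@@]3(C)C[C@]4(O)[C@@H](C)C[C@@H](O[Si](CC)(CC)CC)[C@]134 | intermediate (not isolated)
13 | (3aR,4R,6S,8aS)-6,8a-dimethyl-4-[(triethylsilyl)oxy]perhydroazulene-3,7-dione 1-ethylene ketal, trans-fused | C13(OCCO3)CC(=O)[C@H]2[C@H](O[Si](CC)(CC)CC)C[C@H](C)C(=O)C[C@]12C | intermediate (not isolated)
14 | (3aR,4R,6S,8aS)-4-hydroxy-6,8a-dimethylperhydroazulene-3,7-dione 1-ethylene ketal, trans-fused | C13(OCCO3)CC(=O)[C@H]2[C@H](O)C[C@H](C)C(=O)C[C@]12C | intermediate (not isolated)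
15 | transannular methyl ketal of 14 (oxygen bridge from C4 to C7, methoxy on C7, C3 ketone free, C1 as dioxolane) | C13(OCCO3)CC(=O)[C@H]2[C@H]4C[C@H](C)[C@](OC)(O4)C[C@]12C | intermediate
16 | C3 isopropyl carbinol of 15 (hydroxyl cis to the C8a methyl group, both ketals intact) | C13(OCCO3)C[C@](O)(C(C)C)[C@H]2[C@H]4C[C@H](C)[C@](OC)(O4)C[C@]12C | intermediate (not isolated)
17 | (3S,3aR,4R,6S,8aS)-3,4-dihydroxy-6,8a-dimethyl-3-(propan-2-yl)perhydroazulene-1,7-dione, trans-fused | O=C1C[C@](O)(C(C)C)[C@H]2[C@H](O)C[C@H](C)C(=O)C[C@]12C | intermediate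
18 | 4-[(tert-butyldimethylsilyl)oxy]benzoic acid | CC(C)(C)[Si](C)(C)Oc1ccc(C(=O)O)cc1 | starting material
19 | (3S,3aR,4R,6S,8aS)-3-hydroxy-6,8a-dimethyl-1,7-dioxo-3-(propan-2-yl)perhydroazulen-4-yl 4-[(tert-butyldimethylsilyl)oxy]benzoate | O=C1C[C@](O)(C(C)C)[C@H]2[C@H](OC(=O)c3ccc(O[Si](C)(C)C(C)(C)C)cc3)C[C@H](C)C(=O)C[C@]12C | intermediate
20 | (1R,3S,3aR,4R,6S,8aS)-1,3-dihydroxy-6,8a-dimethyl-7-oxo-3-(propan-2-yl)perhydroazulen-4-yl 4-[(tert-butyldimethylsilyl)oxy]benzoate | O[C@@H]1C[C@](O)(C(C)C)[C@H]2[C@H](OC(=O)c3ccc(O[Si](C)(C)C(C)(C)C)cc3)C[C@H](C)C(=O)C[C@]12C | intermediate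
21 | (1R,3S,3aR,4R,6S,8aS)-1-acetoxy-3-hydroxy-6,8a-dimethyl-7-oxo-3-(propan-2-yl)perhydroazulen-4-yl 4-[(tert-butyldimethylsilyl)oxy]benzoate | CC(=O)O[C@@H]1C[C@](O)(C(C)C)[C@H]2[C@H](OC(=O)c3ccc(O[Si](C)(C)C(C)(C)C)cc3)C[C@H](C)C(=O)C[C@]12C | intermediate
22 | (1R,3S,3aR,4R,8aS)-1-acetoxy-3-hydroxy-6,8a-dimethyl-7-oxo-3-(propan-2-yl)-1,2,3,3a,4,7,8,8a-octahydroazulen-4-yl 4-[(tert-butyldimethylsilyl)oxy]benzoate | CC(=O)O[C@@H]1C[C@](O)(C(C)C)[C@H]2[C@H](OC(=O)c3ccc(O[Si](C)(C)C(C)(C)C)cc3)C=C(C)C(=O)C[C@]12C | intermediate
23 | (1R,3S,3aR,4R,8aS)-1-acetoxy-3-hydroxy-6,8a-dimethyl-7-oxo-3-(propan-2-yl)-1,2,3,3a,4,7,8,8a-octahydroazulen-4-yl 4-hydroxybenzoate | CC(=O)O[C@@H]1C[C@](O)(C(C)C)[C@H]2[C@H](OC(=O)c3ccc(O)cc3)C=C(C)C(=O)C[C@]12C | target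

**Totals.** Total step count: 15. Longest linear sequence: 12 steps (steps 1–3 or steps 4–6, then steps 7–15).

**Steps most likely to fail**

Step 8. The photocycloaddition may attack both enone faces if allylic strain alone does not fix the rotamer about the C3a–C4 bond, or may close in the crossed sense. The fallback sets out from 10 and replaces steric control by hydrogen-bond control. HF·pyridine in THF should remove the silyl group to give the free carbinol F1. Irradiation of F1 at 350 nm in CH2Cl2, where the carbinol is hydrogen-bonded to the enone carbonyl and the rotamer is locked in the same sense, should give the hydroxy photoadduct F2. Treatment of F2 with K2CO3 in MeOH and then PPTS in MeOH, as in step 9, comes back to the route at 15.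

Step 7. The chromium-mediated addition may proceed with low enantioselectivity, or the aldehyde may be lost to silyl enol ether formation under the turnover conditions. The fallback sets out from 4 and 9 and replaces catalyst control by separation and recycling. Coupling without a chiral ligand (CrCl2, NiCl2 cat., DMF; then Et3SiCl, imidazole) should give 10 together with its C5 epimer, the silyl ether F3. The two are diastereomers because of the C3 methyl centre and should separate by chromatography. F3 is recycled: HF·pyridine should give the epimeric carbinol F4; a Mitsunobu reaction with chloroacetic acid (PPh3, DIAD) should invert C5 and give the chloroacetate F5; thiourea and NaHCO3 in EtOH should remove the chloroacetyl group without touching the enol acetate and give the free carbinol F1; Et3SiCl and imidazole then come back to the route at 10.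

Step 14. The dehydrogenation may stall, may give the exocyclic methylene isomer, or may oxidise the late intermediate elsewhere at 70 °C. The fallback sets out from 21 and uses a two-stage Saegusa–Ito oxidation instead. Me3SiOTf and Et3N in CH2Cl2 should give the bis(trimethylsilyl) compound F6 (silyl enol ether toward C6, tertiary hydroxyl silylated as well). Pd(OAc)2 in MeCN at rt, followed by dilute HCl in THF to free the tertiary hydroxyl, comes back to the route at 22.

Further compounds
F1 | step 8 | (3S,5R)-5-hydroxy-3-methyl-5-(6-methyl-8-oxo-1,4-dioxaspiro[4.4]non-6-en-7-yl)pent-1-en-2-yl acetate | O=C1CC2(OCCO2)C(C)=C1[C@H](O)C[C@H](C)C(OC(C)=O)=C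
F2 | step 8 | hydroxy photoadduct (11 without the triethylsilyl group) | O=C1CC2(OCCO2)[C@@]3(C)C[C@]4(OC(C)=O)[C@@H](C)C[C@@H](O)[C@]134
F3 | step 7 | (3S,5S)-3-methyl-5-(6-methyl-8-oxo-1,4-dioxaspiro[4.4]non-6-en-7-yl)-5-[(triethylsilyl)oxy]pent-1-en-2-yl acetate | O=C1CC2(OCCO2)C(C)=C1[C@@H](O[Si](CC)(CC)CC)C[C@H](C)C(OC(C)=O)=C
F4 | step 7 | (3S,5S)-5-hydroxy-3-methyl-5-(6-methyl-8-oxo-1,4-dioxaspiro[4.4]non-6-en-7-yl)pent-1-en-2-yl acetate | O=C1CC2(OCCO2)C(C)=C1[C@@H](O)C[C@H](C)C(OC(C)=O)=C
F5 | step 7 | (3S,5R)-5-(chloroacetoxy)-3-methyl-5-(6-methyl-8-oxo-1,4-dioxaspiro[4.4]non-6-en-7-yl)pent-1-en-2-yl acetate | O=C1CC2(OCCO2)C(C)=C1[C@H](OC(=O)CCl)C[C@H](C)C(OC(C)=O)=C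
F6 | step 14 | 7-(trimethylsilyl) enol ether and 3-O-trimethylsilyl ether of 21 | CC(=O)O[C@@H]1C[C@](O[Si](C)(C)C)(C(C)C)[C@H]2[C@H](OC(=O)c3ccc(O[Si](C)(C)C(C)(C)C)cc3)CC(C)=C(O[Si](C)(C)C)C[C@]12C
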